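The constants are made up; the rest is arithmetic.

Seconds, not hours, are the clock on this bench today, 6.0 s a flask, and this is what you take over.

    2 E → E2 (k1 = 0.59 L mol⁻¹ s⁻¹)
    E + L ⇌ L + D (K2 = 1.7, k2 = 2.7 × 10⁵ L mol⁻¹ s⁻¹)
    Z + L.D → L + X (k3 = 3.7 × 10⁵ L mol⁻¹ s⁻¹)
    L + D ⇌ L.D (K4 = 5900 L mol⁻¹, k4 = 2.0 × 10⁷ L mol⁻¹ s⁻¹)

all flasks: L 0.50 µM; time 6.0 s

| run | E | Z | remark |
|---|---|---|---|
| Saturday's | 0.50 mM | 0.550 mM (fed, over 4.0 s) | all else is in the flask from the start; the feed brings no volume worth counting |
| Thursday's | 0.50 mM (fed, over 4.0 s) | 0.550 mM | all else is in the flask from the start; the feed brings no volume worth counting |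
| Wednesday's | 0.50 mM | 0.550 mM (in portions, 3, over 4.0 s) | first portion at the start, last at 4.0 s |
| Sunday's | 0.50 mM | 0.550 mM | everything together at the start |

- a species is counted by the E in it: one E2 counts as two
- for a step with 2 of a species take k times the square, and two of it per event
- run time (Saturday's): 6.0 s

* which flask leads in amount of X, in percent of the E charged ("all alike" within 1.5 percentage points) (Saturday's / Thursday's / Wednesday's / Sunday's / all alike)
* how much X is there at the end, in percent of the E charged: Saturday's
* how much X is there at the end, in percent of the E charged: Thursday's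
* how much X is there at the end, in percent of the E charged: Wednesday's
* how much X is there at the end, in percent of the E charged: Sunday's

In Sunday's flask you start with E, Z and free L, and no D or X. L turns E into D, D sits on L as L.D, and Z takes L.D off as X. Because L.D falls apart at 3390 s⁻¹, far faster than Z takes it at 204 s⁻¹, L and D stay at binding equilibrium.

So I solve both ends. Late on, D made equals D taken, and [L] cancels, which leaves the standing ratio ρ of D to E (a steady-state ratio): the forward constant of E to D, over its back constant plus the capture term, which is the constant of Z on L.D times the binding constant times [Z]. With Z as charged, ρ is 0.199. With D at ρ times the E charged, L stays 63.1% free.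

Early on, D needs about 1.95 s to reach that ratio. After that, E and D together drain at 0.0627 s⁻¹. Joined, Sunday's gives 22.5% X. In Thursday's, E arrives on average 2.00 s late, which gives less, 12.1%. So do not hold E back. In Saturday's and Wednesday's [Z] moves with the dosing, and I stop there.

The forecast names Sunday's, with 23%, 18%, 22.5% and 27% for Saturday's, Thursday's, Wednesday's and Sunday's. For Sunday's it stands higher than mine, and for Thursday's too. On the order of the flasks it says “withholding Z costs a few points and withholding E costs the most”.

The flasks give 23.1%, 17.6%, 22.5% and 26.7% in that order, so Sunday's leads. In Sunday's at 6.00 s, Z stands at 75.7% of its charge, ρ becomes 0.253, and with E at 57.7% it gives D 14.6%, against 15.3% read. Thursday's flask read at 25.0 s holds Z 32.8% and E 16.2%, so ρ is 0.488 and D should be 7.91%. That flask reads D 9.59%, with X at 73.9%.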